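**Retrosynthetic overview**

1. The strategy rests on ring B: the ether oxygen sits on C1′ and a bromine on the adjacent C2′, the ortho pair that a nucleophile and an electrophile leave when they add across a benzyne triple bond.
2. Last disconnections: C4–Br on ring A (bromination para to the C1 hydroxyl) and the O–CH3 bond that masks the C1 hydroxyl during the aryne step.
3. Key disconnection: O–C1′ and C2′–Br together, back to the phenoxide of 3,6-dibromo-2-methoxyphenol, benzyne (from 2-(trimethylsilyl)phenyl triflate) and C6F5Br as bromine donor.
4. The phenol comes from veratrole by double ortho-lithiation/bromination (C3 and C6) and cleavage of one methyl ether with thiolate.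
5. No ring is formed: ring A is bought as veratrole and ring B as the aryne precursor.

Key step: step 3

Remark: the target is achiral, so only regiochemistry has to be controlled. Ring A is numbered C1 (OH), C2 (O-aryl), C3, C4, C6 (Br), C5 (H); ring B is C1′ (O), C2′ (Br).

**Route**

Step 1
Reactants: 1 veratrole (1,2-dimethoxybenzene)
Product: 3 1,4-dibromo-2,3-dimethoxybenzene (3,6-dibromoveratrole), via 3,6-dilithioveratrole 2 (not isolated)
Conditions: n-BuLi (3 equiv), TMEDA (3 equiv), Et2O/hexane, 0 °C → rt; then BrCCl2CCl2Br (3 equiv), THF, −78 °C → rt
Reagents that add atoms: 1,2-dibromo-1,1,2,2-tetrachloroethane, BrC(Cl)(Cl)C(Cl)(Cl)Br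
Why: Double directed ortho-metalation, in which each methoxy oxygen guides TMEDA-activated n-BuLi to its free ortho position, followed by bromine transfer from the polyhaloethane to both aryllithium carbons, should give the 3,6-dibromide.

Step 2
Reactants: 3 1,4-dibromo-2,3-dimethoxybenzene
Product: 5 3,6-dibromo-2-methoxyphenol, via sodium phenoxide 4 (not isolated)
Conditions: NaSEt (1.5 equiv), DMF, 100 °C; then aq. HCl
Reagents that add atoms: none
Why: Nucleophilic aryl methyl ether cleavage (SN2 attack of ethanethiolate on a methyl carbon) should stop after one methyl, because the phenoxide formed makes the neighbouring aryloxide a poor leaving group, and the two methoxy groups of 3 are equivalent so only one mono-phenol can form.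

Step 3
Reactants: 5 3,6-dibromo-2-methoxyphenol; 6 2-(trimethylsilyl)phenyl trifluoromethanesulfonate; 7 bromopentafluorobenzene
Product: 11 1,4-dibromo-2-(2-bromophenoxy)-3-methoxybenzene, via potassium phenoxide 8 (not isolated), via benzyne 9 (not isolated), via aryloxyphenylpotassium 10 (not isolated)
Conditions: KH (1.05 equiv), THF, 0 °C; then 7 (3 equiv), 6 (1.5 equiv), KF (3 equiv), 18-crown-6 (3 equiv), THF, 0 °C → rt; H2O quench
Reagents that add atoms: none
Why: Fluoride attacks the silicon of 6 and triflate departs, releasing benzyne 9; the oxygen of phenoxide 8 adds to the strained triple bond to form O–C1′, and the carbanion left on the adjacent C2′ (10) takes bromine from the halogen-bond donor 7 to form C2′–Br, with pentafluorophenyl anion as the leaving group. The closest known reaction type is the aryne three-component coupling of a heteroatom nucleophile with an electrophilic halogen source (1,2-heteroatom-halogenation of arynes), which builds on the fluoride-promoted O-arylation of phenols by silylaryl triflates. No ring is closed and no stereocentre is created. Because the two carbons of the benzyne triple bond are equivalent, either mode of addition gives the same ortho pair. The selectivity needed is bromine capture by 10 in preference to its protonation, which the methyl ether on the neighbouring oxygen (no O–H left in the substrate), deprotonation by KH (H2 as the only by-product) and aprotic THF should secure. The phenoxide, hindered by OMe and Br on either side of the oxygen, is weakly nucleophilic, which a free aryne tolerates and which should also slow substitution at the para C–F bond of 7.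

Step 4
Reactants: 11 1,4-dibromo-2-(2-bromophenoxy)-3-methoxybenzene
Product: 13 3,6-dibromo-2-(2-bromophenoxy)phenol, via aryloxydibromoborane 12 (not isolated)
Conditions: BBr3 (1.5 equiv), CH2Cl2, −78 °C → rt; then H2O
Reagents that add atoms: none
Why: Lewis-acid-mediated aryl methyl ether cleavage, in which BBr3 binds the methoxy oxygen and bromide removes the methyl group by SN2, should free the C1 hydroxyl after hydrolysis of the borate ester, while the diaryl ether (no sp3 carbon on oxygen) and the aryl bromides stay untouched.

Step 5
Reactants: 13 3,6-dibromo-2-(2-bromophenoxy)phenol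
Product: 14 3,4,6-tribromo-2-(2-bromophenoxy)phenol
Conditions: Br2 (1.0 equiv), AcOH/CH2Cl2, 0 °C → rt
Reagents that add atoms: bromine, BrBr
Why: Electrophilic aromatic bromination should go to C4 because the free C1 hydroxyl is the strongest donor and its ortho positions C2 and C6 are occupied, leaving only the para position, whereas C5 is meta to the hydroxyl and ring B carries only a weakly donating aryloxy oxygen and a deactivating bromine.

**Compound list**

1 | veratrole (1,2-dimethoxybenzene) | COc1ccccc1OC | starting material
2 | 3,6-dilithioveratrole (3,6-dilithio-1,2-dimethoxybenzene) | COc1c([Li])ccc([Li])c1OC | intermediate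
3 | 1,4-dibromo-2,3-dimethoxybenzene (3,6-dibromoveratrole) | COc1c(Br)ccc(Br)c1OC | intermediate
4 | sodium 3,6-dibromo-2-methoxyphenoxide | COc1c([O-])c(Br)ccc1Br.[Na+] | intermediate
5 | 3,6-dibromo-2-methoxyphenol | COc1c(O)c(Br)ccc1Br | intermediate
6 | 2-(trimethylsilyl)phenyl trifluoromethanesulfonate | C[Si](C)(C)c1ccccc1OS(=O)(=O)C(F)(F)F | starting material
7 | bromopentafluorobenzene | Fc1c(F)c(F)c(Br)c(F)c1F | starting material
8 | potassium 3,6-dibromo-2-methoxyphenoxide | COc1c([O-])c(Br)ccc1Br.[K+] | intermediate
9 | benzyne (1,2-didehydrobenzene) | C1#CC=CC=C1 | intermediate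
10 | 2-(3,6-dibromo-2-methoxyphenoxy)phenylpotassium | COc1c(Br)ccc(Br)c1Oc1ccccc1[K] | intermediate
11 | 1,4-dibromo-2-(2-bromophenoxy)-3-methoxybenzene | COc1c(Br)ccc(Br)c1Oc1ccccc1Br | intermediate
12 | dibromo[3,6-dibromo-2-(2-bromophenoxy)phenoxy]borane | BrB(Br)Oc1c(Br)ccc(Br)c1Oc1ccccc1Br | intermediate
13 | 3,6-dibromo-2-(2-bromophenoxy)phenol | Oc1c(Br)ccc(Br)c1Oc1ccccc1Br | intermediate
14 | 3,4,6-tribromo-2-(2-bromophenoxy)phenol | Oc1c(Br)cc(Br)c(Br)c1Oc1ccccc1Br | target

**Step count and risks**

Total step count: 5. Longest linear sequence: 5 steps (1 → 14); compounds 6 and 7 are bought.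

Steps most likely to fail:

Step 3 (key step). The aryl anion 10 may be protonated before bromine transfer, which would lose the C2′ bromine. The phenoxide 8 may be consumed by substitution at the para C–F bond of 7. Benzyne may be intercepted by pentafluorophenyl anion or bromide. An intramolecular bromine shift from ring A C3 to C2′ would be harmless, since recapture of bromine from 7 at C3 leads to the same compound 11. Fallback, from 5 to 11 without an aryne: (2-bromophenyl)(2,4,6-trimethoxyphenyl)iodonium tosylate F1 would be made in one pot from 1-bromo-2-iodobenzene (mCPBA, TsOH·H2O, MeCN; then 1,3,5-trimethoxybenzene). Phenoxide 8, formed from 5 with t-BuOK in THF, would then be O-arylated by this salt at rt to 40 °C. Metal-free ligand coupling on iodine should transfer the 2-bromophenyl group, the trimethoxyphenyl group leaving as its iodide, and the sequence rejoins the route at 11.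

Step 2. Mono-selectivity may be lost through a second demethylation, or thiolate may attack a C–Br bond (substitution or reductive debromination). Fallback, from 3 to 5 by full cleavage and re-methylation: excess BBr3 (CH2Cl2, −78 °C → rt) should remove both methyl groups to give 3,6-dibromobenzene-1,2-diol F2. One equivalent each of K2CO3 and MeI in DMF at rt should then methylate one of its two equivalent hydroxyls, the mono-anion being the reacting species. Any doubly methylated material is compound 3 and can be recycled; the sequence rejoins the route at 5.

Step 5. Site selectivity between ring A C4 and the position para to oxygen on ring B may be poor, or a second bromination may occur. Fallback, from 5 to 14 with ring B deactivated while ring A is brominated: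
- SNAr of 5 with 1-fluoro-2-nitrobenzene (K2CO3, DMF, 80 °C) should give 1,4-dibromo-2-methoxy-3-(2-nitrophenoxy)benzene F3.
- BBr3 (CH2Cl2) should free 3,6-dibromo-2-(2-nitrophenoxy)phenol F4.
- Br2 in AcOH should then brominate only ring A, para to the hydroxyl, to give 3,4,6-tribromo-2-(2-nitrophenoxy)phenol F5, since the nitro group shuts down ring B.
- Fe/NH4Cl (EtOH/H2O, 70 °C) should reduce the nitro group without touching C–Br, giving 2-(2-aminophenoxy)-3,4,6-tribromophenol F6.
- Diazotisation (NaNO2, aq. HBr, 0 °C) should give 2-(3,4,6-tribromo-2-hydroxyphenoxy)benzenediazonium bromide F7, whose phenol ring has no free ortho or para position for azo coupling.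
- Sandmeyer bromination with CuBr (aq. HBr, 60 °C) then puts bromine on C2′, and the sequence rejoins the route at 14.

**Further compounds**

F1 | step 3 | (2-bromophenyl)(2,4,6-trimethoxyphenyl)iodonium 4-methylbenzenesulfonate | COc1cc(OC)c([I+]c2ccccc2Br)c(OC)c1.Cc1ccc(cc1)S(=O)(=O)[O-]
F2 | step 2 | 3,6-dibromobenzene-1,2-diol | Oc1c(Br)ccc(Br)c1O
F3 | step 5 | 1,4-dibromo-2-methoxy-3-(2-nitrophenoxy)benzene | COc1c(Br)ccc(Br)c1Oc1ccccc1[N+](=O)[O-]
F4 | step 5 | 3,6-dibromo-2-(2-nitrophenoxy)phenol | Oc1c(Br)ccc(Br)c1Oc1ccccc1[N+](=O)[O-]
F5 | step 5 | 3,4,6-tribromo-2-(2-nitrophenoxy)phenol | Oc1c(Br)cc(Br)c(Br)c1Oc1ccccc1[N+](=O)[O-]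
F6 | step 5 | 2-(2-aminophenoxy)-3,4,6-tribromophenol | Oc1c(Br)cc(Br)c(Br)c1Oc1ccccc1N
F7 | step 5 | 2-(3,4,6-tribromo-2-hydroxyphenoxy)benzenediazonium bromide | Oc1c(Br)cc(Br)c(Br)c1Oc1ccccc1[N+]#N.[Br-]
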